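**Plan**

- Feature used: the carbocycle of the target (C1 quaternary, C2 bearing OH, C3 bearing benzoyl, C4 ketone, C4a, C8a bearing the pyran oxygen) is a tetraketide ring. It is isomeric with a 3,3-dialkyl-6-phenacylpyran-2,4-dione whose lactone carbonyl is C2; these locants are used for all intermediates.
- Cuts, in retrosynthetic order: CO2H to CO2Me; the pyran at O–CMe2 and C4a–CH= (back to 3-methylbut-2-enal); the carbocycle at C2–C3 (back to the lactone); PhCO–CH2; C1–prenyl; the enoate C=C (metathesis); the pyrone into an alkylated acetoacetate plus an acetyl unit; C1–CH2 of the side chain.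
- Forward order: chiral side-chain iodide, then the 4-hydroxy-2-pyrone (first ring), then the enoate while only one reactive alkene is present, then C-prenylation to the quaternary lactone, then the phenacyl ketone, then lactone-to-carbocycle recyclisation (second ring), then the 2H-pyran (third ring), then the acid.
- Stereochemistry: the side-chain centre (R in the target) comes from an Evans deconjugative allylation on (S)-4-benzyloxazolidinone. The quaternary centre comes from a Trost asymmetric prenylation of the planar pyronate, and a wrong-face product would be a separable diastereomer. The E-enoate comes from cross-metathesis.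

Key step: step 11

Remarks on the chemistry:
- In step 9 whichever ligand antipode delivers the 3R lactone is used.
- Enolates, alkoxides and metal-bound species are treated as ionised forms of the numbered compounds and carry no number; tautomeric compounds are drawn in one form.

**Route**

Step 1
Reactants: 1 3-methylbut-2-enoic acid; 2 (4S)-4-benzyl-1,3-oxazolidin-2-one
Product: 4 (4S)-4-benzyl-3-(3-methylbut-2-enoyl)-1,3-oxazolidin-2-one, via mixed pivalic anhydride 3 (not isolated)
Conditions: t-BuCOCl, Et3N, THF, −20 °C; then 2, LiCl, −20 °C to rt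
Reagents that add atoms: none
Why: N-acylation of the oxazolidinone through a mixed anhydride (pivaloyl chloride method, LiCl as activator) is the standard route to N-enoyl imides, the hindered pivaloyl carbonyl steering the nucleophile to the 3-methylbut-2-enoyl carbonyl.

Step 2
Reactants: 4 (4S)-4-benzyl-3-(3-methylbut-2-enoyl)-1,3-oxazolidin-2-one; 5 allyl iodide
Product: 6 (4S)-4-benzyl-3-[(2S)-2-(prop-1-en-2-yl)pent-4-enoyl]-1,3-oxazolidin-2-one
Conditions: NaN(SiMe3)2, THF, −78 °C; then 5, −78 to −45 °C; AcOH quench at −78 °C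
Reagents that add atoms: none
Why: Evans alkylation in its deconjugative variant: the base removes a γ-hydrogen to give the sodium-chelated Z-dienolate, which reacts with the allyl halide at the α-carbon on the face away from the benzyl group, so that the double bond moves into the isopropenyl position and the new centre is S.

Step 3
Reactants: 6 (4S)-4-benzyl-3-[(2S)-2-(prop-1-en-2-yl)pent-4-enoyl]-1,3-oxazolidin-2-one
Product: 7 (2S)-2-(prop-1-en-2-yl)pent-4-en-1-ol
Conditions: LiBH4, MeOH (1 equiv), Et2O, 0 °C
Reagents that add atoms: none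
Why: Reductive cleavage of an N-acyl oxazolidinone with LiBH4 takes place at the exocyclic carbonyl under conditions that do not enolise the imide, so the primary alcohol should be obtained without loss of configuration and auxiliary 2 is recovered.

Step 4
Reactants: 7 (2S)-2-(prop-1-en-2-yl)pent-4-en-1-ol
Product: 8 (3S)-3-(iodomethyl)-2-methylhexa-1,5-diene
Conditions: PPh3, I2, imidazole, CH2Cl2, 0 °C
Reagents that add atoms: iodine, [I][I]
Why: Appel-type iodination converts the primary alcohol by SN2 displacement at the CH2 group, one carbon away from the stereocentre, which therefore keeps its arrangement.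

Step 5
Reactants: 8 (3S)-3-(iodomethyl)-2-methylhexa-1,5-diene; 9 methyl acetoacetate
Product: 10 methyl (4R)-2-acetyl-4-(prop-1-en-2-yl)hept-6-enoate (both C2 epimers)
Conditions: NaH, 9 (2 equiv), THF–DMF, 0 to 55 °C
Reagents that add atoms: none
Why: Acetoacetic ester alkylation: the soft sodium enolate of 9 displaces the primary iodide at carbon, excess 9 holds back dialkylation, and the new C2 centre is of no consequence because it becomes sp2 in step 7.

Step 6
Reactants: 10 methyl (4R)-2-acetyl-4-(prop-1-en-2-yl)hept-6-enoate; 11 N-methoxy-N-methylacetamide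
Product: 12 methyl (4R)-2-(3-oxobutanoyl)-4-(prop-1-en-2-yl)hept-6-enoate
Conditions: LiN(i-Pr)2 (2.2 equiv), THF, −78 to 0 °C; then 11, −78 to 0 °C; AcOH quench
Reagents that add atoms: none
Why: γ-Acylation of a β-keto ester dianion: the second deprotonation makes the terminal CH2 carbanion the most nucleophilic site, and a Weinreb amide serves as acetyl donor because its chelated adduct does not collapse to the diketone before the quench.

Step 7
Reactants: 12 methyl (4R)-2-(3-oxobutanoyl)-4-(prop-1-en-2-yl)hept-6-enoate
Product: 13 4-hydroxy-6-methyl-3-[(2R)-2-(prop-1-en-2-yl)pent-4-en-1-yl]-2H-pyran-2-one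
Conditions: DBU (1.2 equiv), toluene, 80 °C; then cold dilute aq. HCl
Reagents that add atoms: none
Why: Base-mediated lactonisation of a 3,5-dioxo ester, in which the enol oxygen of the terminal ketone attacks the ester with loss of methanol, is the usual way to 3-alkyl-4-hydroxy-6-methyl-2-pyrones.

Step 8
Reactants: 13 4-hydroxy-6-methyl-3-[(2R)-2-(prop-1-en-2-yl)pent-4-en-1-yl]-2H-pyran-2-one; 14 methyl methacrylate
Product: 15 methyl (2E,5R)-5-[(4-hydroxy-6-methyl-2-oxo-2H-pyran-3-yl)methyl]-2,6-dimethylhepta-2,6-dienoate
Conditions: second-generation Grubbs catalyst (5 mol %), 14 (15 equiv), 1,4-benzoquinone (10 mol %), CH2Cl2, 40 °C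
Reagents that add atoms: none
Why: Olefin cross-metathesis of a monosubstituted alkene with a methacrylate is known to give the trisubstituted E-enoate, and it is placed here because the α-branched isopropenyl group is inert, no prenyl group is yet present to compete by ring closure, and a methyl ester is the one ester that methoxide in step 11 leaves unchanged.

Step 9
Reactants: 15 methyl (2E,5R)-5-[(4-hydroxy-6-methyl-2-oxo-2H-pyran-3-yl)methyl]-2,6-dimethylhepta-2,6-dienoate; 16 3-methylbut-2-en-1-yl acetate (prenyl acetate)
Product: 17 methyl (2E,5R)-2,6-dimethyl-5-{[(3R)-6-methyl-3-(3-methylbut-2-en-1-yl)-2,4-dioxo-3,4-dihydro-2H-pyran-3-yl]methyl}hepta-2,6-dienoate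
Conditions: Pd2(dba)3·CHCl3 (2.5 mol %), DACH-phenyl Trost ligand, i.e. N,N'-(trans-cyclohexane-1,2-diyl)bis[2-(diphenylphosphanyl)benzamide] (7.5 mol %, antipode giving 17), 16 (1.2 equiv), Et3N (1.2 equiv), CH2Cl2, 0 °C to rt
Reagents that add atoms: none
Why: Tsuji–Trost asymmetric allylic alkylation of a cyclic β-keto lactone enolate: the triethylammonium pyronate attacks the unsubstituted terminus of the 1,1-dimethylallyl complex of palladium at C3, any O-prenyl ether re-ionises under zerovalent palladium and funnels to carbon, and the chiral pocket of the ligand selects the face of the planar pyronate so that the quaternary centre forms as 3R.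

Step 10
Reactants: 17 methyl (2E,5R)-2,6-dimethyl-5-{[(3R)-6-methyl-3-(3-methylbut-2-en-1-yl)-2,4-dioxo-3,4-dihydro-2H-pyran-3-yl]methyl}hepta-2,6-dienoate; 18 1-benzoyl-1H-benzotriazole
Product: 19 methyl (2E,5R)-2,6-dimethyl-5-{[(3R)-3-(3-methylbut-2-en-1-yl)-2,4-dioxo-6-(2-oxo-2-phenylethyl)-3,4-dihydro-2H-pyran-3-yl]methyl}hepta-2,6-dienoate
Conditions: LiN(SiMe3)2 (2.2 equiv), THF, −78 °C; then 18 (1.1 equiv), −78 to −40 °C; AcOH quench at −78 °C
Reagents that add atoms: none
Why: γ-Acylation of the extended lithium enolate of a vinylogous ester, as practised with 6-methyl-1,3-dioxin-4-ones: the ring carbon next to the ketone is quaternary, so the 6-methyl group is the only enolisable position of the ketone system, the N-acylbenzotriazole transfers benzoyl to carbon without setting an alkoxide free, and the second equivalent of base stores the product as its diketonate until the cold acidic quench.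

Step 11
Reactants: 19 methyl (2E,5R)-2,6-dimethyl-5-{[(3R)-3-(3-methylbut-2-en-1-yl)-2,4-dioxo-6-(2-oxo-2-phenylethyl)-3,4-dihydro-2H-pyran-3-yl]methyl}hepta-2,6-dienoate
Product: 21 methyl (2E,5R)-5-{[(1R)-3-benzoyl-2,6-dihydroxy-1-(3-methylbut-2-en-1-yl)-4-oxocyclohexa-2,5-dien-1-yl]methyl}-2,6-dimethylhepta-2,6-dienoate, via acyclic triketo diester 20 (not isolated)
Conditions: NaOMe (3 equiv), dry MeOH–THF, 0 to 40 °C; then cold 1 M HCl to pH 3
Reagents that add atoms: none
Why: Methoxide adds to the lactone carbonyl C2 of 19, the acyl group of an enol ester, and the ring opens to methyl ester 20, whose triketide chain is present as its dianion. The carbanion at the phenacyl carbon C3, flanked by the freed C4 ketone and the benzoyl group, then adds to the ester carbonyl and expels methoxide, forming the C2–C3 bond; this is a Dieckmann condensation, and its closest relative is the base-mediated recyclisation of 6-(2-oxoalkyl)-4-hydroxy-2-pyrones to acylphloroglucinols. The carbocycle closes in the 6-exo-trig mode, the attacked ester C=O lying outside the ring being formed. No stereocentre is created: C1 carries no hydrogen and takes no part, so the configuration set in step 9 is carried through, and the benzoyl group keeps C2 and C8a different so that no symmetric trione can intervene. The step needs C-acylation by C3 and not return to the lactone or attack by another carbon; the C4a carbanion could only close a four-membered ring, the quaternary ester cannot enolise, and the product leaves all equilibria as its β-triketonate, which is far less basic than methoxide. The side-chain methyl ester is invariant under methoxide in methanol.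

Step 12
Reactants: 21 methyl (2E,5R)-5-{[(1R)-3-benzoyl-2,6-dihydroxy-1-(3-methylbut-2-en-1-yl)-4-oxocyclohexa-2,5-dien-1-yl]methyl}-2,6-dimethylhepta-2,6-dienoate; 22 3-methylbut-2-enal
Product: 24 methyl (2E,5R)-5-{[(8S)-6-benzoyl-7-hydroxy-2,2-dimethyl-8-(3-methylbut-2-en-1-yl)-5-oxo-5,8-dihydro-2H-chromen-8-yl]methyl}-2,6-dimethylhepta-2,6-dienoate, via alkylidene trione 23 (not isolated)
Conditions: 22 (3 equiv), ethylenediammonium diacetate (20 mol %), pyridine, 60 °C
Reagents that add atoms: none
Why: Knoevenagel condensation at C4a, the only unsubstituted carbon between two carbonyl groups, gives 1-oxatriene 23, which closes by oxa-6π electrocyclisation; in pyridine the β-triketone (C2, C3-benzoyl, C4) stays ionised, closure onto the C4 oxygen would break that delocalised anion whereas closure onto the C8a oxygen leaves it intact, and because the electrocyclisation is reversible this thermodynamic bias should decide the outcome.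

Step 13
Reactants: 24 methyl (2E,5R)-5-{[(8S)-6-benzoyl-7-hydroxy-2,2-dimethyl-8-(3-methylbut-2-en-1-yl)-5-oxo-5,8-dihydro-2H-chromen-8-yl]methyl}-2,6-dimethylhepta-2,6-dienoate
Product: 25 (2E,5R)-5-{[(8S)-6-benzoyl-7-hydroxy-2,2-dimethyl-8-(3-methylbut-2-en-1-yl)-5-oxo-5,8-dihydro-2H-chromen-8-yl]methyl}-2,6-dimethylhepta-2,6-dienoic acid
Conditions: LiOH·H2O (6 equiv), THF–MeOH–H2O, 40 °C; then cold 1 M HCl to pH 3
Reagents that add atoms: lithium hydroxide monohydrate, [Li+].[OH-].O
Why: Saponification of the methyl enoate with LiOH: the β-triketone is an anion under these conditions and thereby shielded from hydroxide, no stereocentre is enolisable, and brief cold acidification should return the free acid without touching the prenyl and pyran alkenes.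

**Compound list**

1 | 3-methylbut-2-enoic acid | CC(C)=CC(=O)O | starting material
2 | (4S)-4-benzyl-1,3-oxazolidin-2-one | O=C1N[C@@H](Cc2ccccc2)CO1 | starting material
3 | 3-methylbut-2-enoic pivalic anhydride (not isolated) | CC(C)=CC(=O)OC(=O)C(C)(C)C | intermediate
4 | (4S)-4-benzyl-3-(3-methylbut-2-enoyl)-1,3-oxazolidin-2-one | CC(C)=CC(=O)N1[C@@H](Cc2ccccc2)COC1=O | intermediate
5 | allyl iodide (3-iodoprop-1-ene) | C=CCI | starting material
6 | (4S)-4-benzyl-3-[(2S)-2-(prop-1-en-2-yl)pent-4-enoyl]-1,3-oxazolidin-2-one | C=C(C)[C@H](CC=C)C(=O)N1[C@@H](Cc2ccccc2)COC1=O | intermediate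
7 | (2S)-2-(prop-1-en-2-yl)pent-4-en-1-ol | C=C(C)[C@H](CC=C)CO | intermediate
8 | (3S)-3-(iodomethyl)-2-methylhexa-1,5-diene | C=C(C)[C@H](CC=C)CI | intermediate
9 | methyl acetoacetate | COC(=O)CC(C)=O | starting material
10 | methyl (4R)-2-acetyl-4-(prop-1-en-2-yl)hept-6-enoate (both C2 epimers) | C=C(C)[C@H](CC=C)CC(C(C)=O)C(=O)OC | intermediate
11 | N-methoxy-N-methylacetamide | CON(C)C(C)=O | starting material
12 | methyl (4R)-2-(3-oxobutanoyl)-4-(prop-1-en-2-yl)hept-6-enoate (C2 epimers and enol forms) | C=C(C)[C@H](CC=C)CC(C(=O)CC(C)=O)C(=O)OC | intermediate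
13 | 4-hydroxy-6-methyl-3-[(2R)-2-(prop-1-en-2-yl)pent-4-en-1-yl]-2H-pyran-2-one | C=C(C)[C@H](CC=C)CC1=C(O)C=C(C)OC1=O | intermediate
14 | methyl methacrylate | C=C(C)C(=O)OC | starting material
15 | methyl (2E,5R)-5-[(4-hydroxy-6-methyl-2-oxo-2H-pyran-3-yl)methyl]-2,6-dimethylhepta-2,6-dienoate | C=C(C)[C@H](C/C=C(\C)C(=O)OC)CC1=C(O)C=C(C)OC1=O | intermediate
16 | 3-methylbut-2-en-1-yl acetate (prenyl acetate) | CC(C)=CCOC(C)=O | starting material
17 | methyl (2E,5R)-2,6-dimethyl-5-{[(3R)-6-methyl-3-(3-methylbut-2-en-1-yl)-2,4-dioxo-3,4-dihydro-2H-pyran-3-yl]methyl}hepta-2,6-dienoate | C=C(C)[C@H](C/C=C(\C)C(=O)OC)C[C@@]1(CC=C(C)C)C(=O)OC(C)=CC1=O | intermediate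
18 | 1-benzoyl-1H-benzotriazole | O=C(c1ccccc1)n1nnc2ccccc21 | starting material
19 | methyl (2E,5R)-2,6-dimethyl-5-{[(3R)-3-(3-methylbut-2-en-1-yl)-2,4-dioxo-6-(2-oxo-2-phenylethyl)-3,4-dihydro-2H-pyran-3-yl]methyl}hepta-2,6-dienoate (precursor of the key step) | C=C(C)[C@H](C/C=C(\C)C(=O)OC)C[C@@]1(CC=C(C)C)C(=O)OC(CC(=O)c2ccccc2)=CC1=O | intermediate
20 | methyl (2R)-2-[(2R,4E)-6-methoxy-5-methyl-6-oxo-2-(prop-1-en-2-yl)hex-4-en-1-yl]-2-(3-methylbut-2-en-1-yl)-3,5,7-trioxo-7-phenylheptanoate (not isolated) | C=C(C)[C@H](C/C=C(\C)C(=O)OC)C[C@@](CC=C(C)C)(C(=O)OC)C(=O)CC(=O)CC(=O)c1ccccc1 | intermediate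
21 | methyl (2E,5R)-5-{[(1R)-3-benzoyl-2,6-dihydroxy-1-(3-methylbut-2-en-1-yl)-4-oxocyclohexa-2,5-dien-1-yl]methyl}-2,6-dimethylhepta-2,6-dienoate (product of the key step) | C=C(C)[C@H](C/C=C(\C)C(=O)OC)C[C@@]1(CC=C(C)C)C(O)=C(C(=O)c2ccccc2)C(=O)C=C1O | intermediate
22 | 3-methylbut-2-enal | CC(C)=CC=O | starting material
23 | methyl (2E,5R)-5-{[(1S)-3-benzoyl-2-hydroxy-5-(3-methylbut-2-en-1-ylidene)-1-(3-methylbut-2-en-1-yl)-4,6-dioxocyclohex-2-en-1-yl]methyl}-2,6-dimethylhepta-2,6-dienoate (exocyclic alkene geometry not fixed; not isolated) | C=C(C)[C@H](C/C=C(\C)C(=O)OC)C[C@@]1(CC=C(C)C)C(O)=C(C(=O)c2ccccc2)C(=O)C(=CC=C(C)C)C1=O | intermediate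
24 | methyl (2E,5R)-5-{[(8S)-6-benzoyl-7-hydroxy-2,2-dimethyl-8-(3-methylbut-2-en-1-yl)-5-oxo-5,8-dihydro-2H-chromen-8-yl]methyl}-2,6-dimethylhepta-2,6-dienoate | C=C(C)[C@H](C/C=C(\C)C(=O)OC)C[C@@]1(CC=C(C)C)C(O)=C(C(=O)c2ccccc2)C(=O)C2=C1OC(C)(C)C=C2 | intermediate
25 | (2E,5R)-5-{[(8S)-6-benzoyl-7-hydroxy-2,2-dimethyl-8-(3-methylbut-2-en-1-yl)-5-oxo-5,8-dihydro-2H-chromen-8-yl]methyl}-2,6-dimethylhepta-2,6-dienoic acid (CNP0333091.1) | C=C(C)[C@H](C/C=C(\C)C(=O)O)C[C@@]1(CC=C(C)C)C(O)=C(C(=O)c2ccccc2)C(=O)C2=C1OC(C)(C)C=C2 | target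

**Step count and risks**

Total step count: 13. Longest linear sequence: 13 steps (1 to 25; all other building blocks are commercial).

Steps most likely to fail:

1. Step 9. The pyronate may attack the allyl complex with poor facial selectivity, or at the substituted allyl terminus, or through oxygen without returning to carbon. The fallback sets out from 15 and comes back at 17. It gives up catalyst control and uses the side-chain stereocentre as a handle for separation. Pyrone 15 is prenylated with 16 and Et3N under achiral Pd(PPh3)4 in THF, which should give 17 together with its C3 epimer methyl (2E,5R)-2,6-dimethyl-5-{[(3S)-6-methyl-3-(3-methylbut-2-en-1-yl)-2,4-dioxo-3,4-dihydro-2H-pyran-3-yl]methyl}hepta-2,6-dienoate F1. The two are diastereomers, so preparative chromatography should part them, and 17 goes on to step 10.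

2. Step 12. The oxatriene may close through the C4 oxygen instead of the C8a oxygen, or the two pyran isomers may equilibrate to the wrong side. The fallback sets out from 21 and comes back at 24. It removes the C4 oxygen from play before the condensation. Trione 21 is treated with BF3·OEt2 and i-Pr2NEt in CH2Cl2 at 0 °C to give the difluoroboron chelate of 21 F2, with boron expected to bridge the benzoyl oxygen and the C4 oxygen, the less hindered of the two ring oxygens next to the benzoyl group. Condensation of F2 with 22 (n-BuNH2 as catalyst, ethyl acetate, 50 °C) can then close only onto the C8a carbonyl and should give the difluoroboron chelate of 24 F3. Sodium oxalate in aqueous methanol takes the boron off and returns 24.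

3. Step 11. The stabilised C3 carbanion may add too slowly to the hindered quaternary ester, so that retro-Claisen cleavage or, with traces of water, hydrolysis and decarboxylation of the opened lactone take over. The fallback sets out from 19 and comes back at 21. It forms the same C2–C3 bond from a better acyl donor. Lactone 19 is opened with ethanethiol and Et3N in CH2Cl2 to the S-ethyl thioester analogue of 20 F4. Soft enolisation with MgBr2·OEt2 and i-Pr2NEt in CH2Cl2 should then close the carbocycle by a thioester Dieckmann condensation, magnesium holding the diketone enolate and the thioester together, and give 21.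

Further compounds
F1 | step 9 | methyl (2E,5R)-2,6-dimethyl-5-{[(3S)-6-methyl-3-(3-methylbut-2-en-1-yl)-2,4-dioxo-3,4-dihydro-2H-pyran-3-yl]methyl}hepta-2,6-dienoate (C3 epimer of 17) | C=C(C)[C@H](C/C=C(\C)C(=O)OC)C[C@]1(CC=C(C)C)C(=O)OC(C)=CC1=O
F2 | step 12 | difluoroboron chelate of 21 (boron between the benzoyl oxygen and the C4 oxygen) | C=C(C)[C@H](C/C=C(\C)C(=O)OC)C[C@@]1(CC=C(C)C)C(=O)C2=C(O[B-](F)(F)[O+]=C2c2ccccc2)C=C1O
F3 | step 12 | difluoroboron chelate of 24 | C=C(C)[C@H](C/C=C(\C)C(=O)OC)C[C@@]1(CC=C(C)C)C(=O)C2=C(O[B-](F)(F)[O+]=C2c2ccccc2)C2=C1OC(C)(C)C=C2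
F4 | step 11 | S-ethyl thioester analogue of 20 | C=C(C)[C@H](C/C=C(\C)C(=O)OC)C[C@@](CC=C(C)C)(C(=O)SCC)C(=O)CC(=O)CC(=O)c1ccccc1
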